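**Plan**

1. Ring A (the tetrahydrofuran) is numbered O1, C2 (aryl), C3 (CH2OH), C4 (aroyl), C5. C5 is a lone methylene between O1 and the ketone α-carbon C4, so it is a formaldehyde carbon; the C3‑CH2OH/C4‑aroyl pair is the hydrolysed form of a 5‑aryl‑2,3‑dihydrofuran (ring B) whose nucleophilic enol ether carbon is C4.
2. Retrosynthesis: the two phenol O–benzyl bonds are cut first, then C4–C5 (ring B re-closed), which leaves a methoxymethyl ether on the C2 oxygen. Ring B is then cut at its enol ether C–O bond, next the aryl–C(=O) bond (aryllithium plus butyrolactone), and last C2–C3 (aldol).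
3. Forward: syn aldol (C2–C3), MOM ether, reduction and lactonisation to a β‑substituted butyrolactone, aryllithium addition and cyclodehydration to ring B. Ring A is then closed onto ring B by oxocarbenium–enol ether cyclisation, ring B is opened by water, and the benzyl groups are removed.
4. Stereochemistry: C2 (S) and C3 (R) come from an Evans syn aldol controlled by (S)‑4‑benzyloxazolidin‑2‑one. C4 (R) comes from the obligatory cis fusion of rings A and B in the key step and meets no base afterwards.

Key step: step 10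

Remark: 4‑bromo‑2,6‑dimethoxyphenol and mono‑tert‑butyl succinate are taken as catalogue compounds; 17, 21 and 22 are drawn as open γ‑hydroxy ketones although each can equilibrate with its cyclic hemiketal.

**Step 1**
Reactants: 1 syringaldehyde (4‑hydroxy‑3,5‑dimethoxybenzaldehyde)
Product: 2 4‑(benzyloxy)‑3,5‑dimethoxybenzaldehyde
Conditions: BnBr, K2CO3, DMF, 60 °C
Reagents that add atoms: benzyl bromide, BrCc1ccccc1
Why: Williamson ether synthesis, in which the phenoxide formed with K2CO3 displaces bromide from benzyl bromide by SN2; no stereocentre is involved.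

**Step 2**
Reactants: 3 4‑bromo‑2,6‑dimethoxyphenol
Product: 4 2‑(benzyloxy)‑5‑bromo‑1,3‑dimethoxybenzene
Conditions: BnBr, K2CO3, DMF, 60 °C
Reagents that add atoms: benzyl bromide, BrCc1ccccc1
Why: Williamson ether synthesis as in step 1; the aryl bromide is inert to these conditions.

**Step 3**
Reactants: 5 mono‑tert‑butyl succinate (4‑tert‑butoxy‑4‑oxobutanoic acid); 6 (S)‑4‑benzyloxazolidin‑2‑one
Product: 8 tert‑butyl 4‑[(S)‑4‑benzyl‑2‑oxooxazolidin‑3‑yl]‑4‑oxobutanoate, via mixed pivalic anhydride 7 (not isolated)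
Conditions: PivCl, Et3N, THF, −20 °C; then 6, LiCl, −20 °C → rt
Reagents that add atoms: none
Why: Mixed-anhydride N‑acylation of the oxazolidinone (LiCl/Et3N activation), in which nitrogen attacks the unhindered succinyl carbonyl of 7 rather than the pivaloyl carbonyl; no stereocentre is formed.

**Step 4**
Reactants: 8 tert‑butyl 4‑[(S)‑4‑benzyl‑2‑oxooxazolidin‑3‑yl]‑4‑oxobutanoate; 2 4‑(benzyloxy)‑3,5‑dimethoxybenzaldehyde
Product: 10 tert‑butyl (3S,4S)‑3‑[(S)‑4‑benzyl‑2‑oxooxazolidine‑3‑carbonyl]‑4‑[4‑(benzyloxy)‑3,5‑dimethoxyphenyl]‑4‑hydroxybutanoate, via Z‑boron enolate 9 (not isolated)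
Conditions: Bu2BOTf, i‑Pr2NEt, CH2Cl2, 0 °C; then 2, −78 → 0 °C; pH 7 buffer, MeOH, 30% H2O2, 0 °C
Reagents that add atoms: none
Why: Evans syn aldol reaction, in which soft enolisation gives the Z‑boron enolate of the imide only (not of the ester) and a closed chair transition state with opposed imide carbonyls lets the aldehyde add to the enolate face away from the auxiliary benzyl group; this sets the carbinol carbon (later C2, S) and the α‑carbon (later C3) as the syn pair, and the tert‑butyl ester is too hindered to lactonise with the new hydroxyl.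

**Step 5**
Reactants: 10 the syn aldol adduct; 11 chloromethyl methyl ether
Product: 12 tert‑butyl (3S,4S)‑3‑[(S)‑4‑benzyl‑2‑oxooxazolidine‑3‑carbonyl]‑4‑[4‑(benzyloxy)‑3,5‑dimethoxyphenyl]‑4‑(methoxymethoxy)butanoate
Conditions: MOMCl, i‑Pr2NEt, Bu4NI (cat.), CH2Cl2, 0 → 40 °C
Reagents that add atoms: none
Why: Methoxymethyl ether formation by O‑alkylation of the secondary alcohol under amine base too weak to cause retro‑aldol cleavage; the acetal carbon installed here is the future C5 and no stereocentre is touched.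

**Step 6**
Reactants: 12 the MOM‑protected imide
Product: 13 tert‑butyl (3R,4S)‑4‑[4‑(benzyloxy)‑3,5‑dimethoxyphenyl]‑3‑(hydroxymethyl)‑4‑(methoxymethoxy)butanoate
Conditions: LiBH4, MeOH (1 equiv), THF, 0 °C
Reagents that add atoms: none
Why: LiBH4 reductive cleavage of the N‑acyloxazolidinone, in which hydride attacks the activated exocyclic imide carbonyl far faster than the tert‑butyl ester, the auxiliary is released and the α‑centre is not epimerised under these non-enolising conditions.

**Step 7**
Reactants: 13 the hydroxy tert‑butyl ester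
Product: 14 (R)‑4‑{(S)‑[4‑(benzyloxy)‑3,5‑dimethoxyphenyl](methoxymethoxy)methyl}dihydrofuran‑2(3H)‑one
Conditions: KOt‑Bu (0.1 equiv), THF, 0 °C
Reagents that add atoms: none
Why: Base-catalysed lactonisation (intramolecular transesterification), in which the primary alkoxide closes 5‑exo‑trig onto the ester and expels tert‑butoxide, which carries the chain; neither stereocentre is α to a carbonyl, so none can epimerise.

**Step 8**
Reactants: 14 the β‑substituted butyrolactone; 4 2‑(benzyloxy)‑5‑bromo‑1,3‑dimethoxybenzene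
Product: 17 (3R,4S)‑1,4‑bis[4‑(benzyloxy)‑3,5‑dimethoxyphenyl]‑3‑(hydroxymethyl)‑4‑(methoxymethoxy)butan‑1‑one, via aryllithium 15 (not isolated), via lithium lactolate 16 (not isolated)
Conditions: 4, n‑BuLi, THF, −78 °C; then 14, −78 °C; AcOH, −78 °C → rt
Reagents that add atoms: none
Why: Bromine–lithium exchange followed by 1,2‑addition of the aryllithium to the lactone carbonyl, where the tetrahedral lithium lactolate persists at −78 °C so that the ketone is released only on protonation and a second addition is avoided; the stereocentres are remote from the reacting carbonyl.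

**Step 9**
Reactants: 17 the γ‑hydroxy aryl ketone
Product: 18 (R)‑5‑[4‑(benzyloxy)‑3,5‑dimethoxyphenyl]‑3‑{(S)‑[4‑(benzyloxy)‑3,5‑dimethoxyphenyl](methoxymethoxy)methyl}‑2,3‑dihydrofuran
Conditions: PPTS (5 mol%), 4 Å MS, toluene, 60 °C; then Et3N
Reagents that add atoms: none
Why: Acid-catalysed cyclodehydration of a γ‑hydroxy aryl ketone, in which the primary hydroxyl closes to the cyclic hemiketal, PPTS ionises it to the aryl-stabilised oxocarbenium ion and loss of a proton from the only α‑CH2 gives the 5‑aryl‑2,3‑dihydrofuran (ring B); the acid is too weak to ionise the MOM acetal.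

**Step 10**
Reactants: 18 the dihydrofuran MOM ether
Product: 21 ciwujiatone dibenzyl ether, via methylene oxocarbenium triflate 19 (not isolated), via bicyclic oxocarbenium triflate 20 (not isolated)
Conditions: TMSOTf (1.2 equiv), 2,6‑di‑tert‑butyl‑4‑methylpyridine (1.5 equiv), CH2Cl2 (0.01 M), −78 → −40 °C; then THF/aq NaOAc–AcOH buffer (pH 5), 0 °C → rt
Reagents that add atoms: water, O
Why: Proposed new method: TMSOTf silylates the unhindered methoxy oxygen of the acetal, MeOSiMe3 departs and the O1=C5H2 oxocarbenium ion 19 is attacked at C5 by the enol ether β‑carbon C4 of ring B, which forms C4–C5 and the aryl-stabilised bicyclic oxocarbenium ion 20; the pH 5 quench hydrates 20 to the hemiketal, which opens to the γ‑hydroxy ketone 21. The closest known reactions are the Lewis-acid addition of acetals to enol ethers (Müller‑Cunradi–Pieroh reaction), Prins-type cyclisations of alkoxymethyl ethers onto tethered π‑nucleophiles, and the enol–oxocarbenium and enol–iminium ring closures that give 3‑acyltetrahydrofurans and 3‑acylpyrrolidines (the latter in the aza‑Cope–Mannich reaction); capture of a MOM-derived oxocarbenium ion by a tethered cyclic enol ether in a bicyclisation is not a described case. Ring A closes in a mode that is formally 5‑endo‑trig at the C5=O1(+) bond and exo with respect to the enol ether double bond, a closure that cationic C=O(+) and C=N(+) electrophiles undergo readily although it is disfavoured for neutral trigonal carbon. C4 is the only new stereocentre and is controlled by ring fusion: ring A shares the C3–C4 bond with ring B, the bicyclo[3.3.0] system can only be cis-fused, so H4 ends cis to H3 (4R), and even if 20 rests as a methyl ketal or loses H4 to the base, hydrolysis or reprotonation can only pass through the cis-fused ion. The step needs ionisation of the acetal on its methoxy side rather than at the benzylic C2–O bond, and capture of 19 by C4 rather than by the electron-rich arene or a second molecule; the known preference of TMSOTf for the methoxy oxygen of alkyl MOM ethers, the low temperature, the hindered non-nucleophilic pyridine that removes adventitious acid, the dilution and the high nucleophilicity of an α‑aryl enol ether held within five-ring reach of C5 are relied on for this.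

**Step 11**
Reactants: 21 ciwujiatone dibenzyl ether
Product: 22 ciwujiatone
Conditions: H2 (1 atm), 10% Pd/C, EtOAc, rt
Reagents that add atoms: none
Why: Catalytic hydrogenolysis of aryl benzyl ethers over Pd/C, where O‑benzyl phenol ethers should cleave much faster than the electron-rich aryl ketone is reduced or the ring benzylic C–O bond is cut; the neutral medium leaves the ketone α‑centre C4 untouched.

**Compound list**

1 | syringaldehyde | COc1cc(C=O)cc(OC)c1O | starting material
2 | 4‑(benzyloxy)‑3,5‑dimethoxybenzaldehyde | COc1cc(C=O)cc(OC)c1OCc1ccccc1 | intermediate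
3 | 4‑bromo‑2,6‑dimethoxyphenol | COc1cc(Br)cc(OC)c1O | starting material
4 | 2‑(benzyloxy)‑5‑bromo‑1,3‑dimethoxybenzene | COc1cc(Br)cc(OC)c1OCc1ccccc1 | intermediate
5 | mono‑tert‑butyl succinate | CC(C)(C)OC(=O)CCC(=O)O | starting material
6 | (S)‑4‑benzyloxazolidin‑2‑one | O=C1N[C@@H](Cc2ccccc2)CO1 | starting material
7 | mixed pivalic anhydride of 5 (not isolated) | CC(C)(C)OC(=O)CCC(=O)OC(=O)C(C)(C)C | intermediate
8 | tert‑butyl 4‑[(S)‑4‑benzyl‑2‑oxooxazolidin‑3‑yl]‑4‑oxobutanoate | CC(C)(C)OC(=O)CCC(=O)N1[C@@H](Cc2ccccc2)COC1=O | intermediate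
9 | Z‑dibutylboron enolate of 8 (not isolated) | CCCCB(CCCC)O/C(=C\CC(=O)OC(C)(C)C)N1[C@@H](Cc2ccccc2)COC1=O | intermediate
10 | tert‑butyl (3S,4S)‑3‑[(S)‑4‑benzyl‑2‑oxooxazolidine‑3‑carbonyl]‑4‑[4‑(benzyloxy)‑3,5‑dimethoxyphenyl]‑4‑hydroxybutanoate | O[C@H](c1cc(OC)c(OCc2ccccc2)c(OC)c1)[C@H](CC(=O)OC(C)(C)C)C(=O)N1[C@@H](Cc2ccccc2)COC1=O | intermediate
11 | chloromethyl methyl ether | COCCl | starting material
12 | tert‑butyl (3S,4S)‑3‑[(S)‑4‑benzyl‑2‑oxooxazolidine‑3‑carbonyl]‑4‑[4‑(benzyloxy)‑3,5‑dimethoxyphenyl]‑4‑(methoxymethoxy)butanoate | COCO[C@H](c1cc(OC)c(OCc2ccccc2)c(OC)c1)[C@H](CC(=O)OC(C)(C)C)C(=O)N1[C@@H](Cc2ccccc2)COC1=O | intermediate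
13 | tert‑butyl (3R,4S)‑4‑[4‑(benzyloxy)‑3,5‑dimethoxyphenyl]‑3‑(hydroxymethyl)‑4‑(methoxymethoxy)butanoate | COCO[C@H](c1cc(OC)c(OCc2ccccc2)c(OC)c1)[C@H](CC(=O)OC(C)(C)C)CO | intermediate
14 | (R)‑4‑{(S)‑[4‑(benzyloxy)‑3,5‑dimethoxyphenyl](methoxymethoxy)methyl}dihydrofuran‑2(3H)‑one | COCO[C@H](c1cc(OC)c(OCc2ccccc2)c(OC)c1)[C@H]1COC(=O)C1 | intermediate
15 | [4‑(benzyloxy)‑3,5‑dimethoxyphenyl]lithium (not isolated) | [Li]c1cc(OC)c(OCc2ccccc2)c(OC)c1 | intermediate
16 | lithium lactolate from 14 and 15 (not isolated; new ketal carbon undefined) | COCO[C@H](c1cc(OC)c(OCc2ccccc2)c(OC)c1)[C@H]1COC([O-])(c2cc(OC)c(OCc3ccccc3)c(OC)c2)C1.[Li+] | intermediate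
17 | (3R,4S)‑1,4‑bis[4‑(benzyloxy)‑3,5‑dimethoxyphenyl]‑3‑(hydroxymethyl)‑4‑(methoxymethoxy)butan‑1‑one | COCO[C@H](c1cc(OC)c(OCc2ccccc2)c(OC)c1)[C@H](CC(=O)c1cc(OC)c(OCc2ccccc2)c(OC)c1)CO | intermediate
18 | (R)‑5‑[4‑(benzyloxy)‑3,5‑dimethoxyphenyl]‑3‑{(S)‑[4‑(benzyloxy)‑3,5‑dimethoxyphenyl](methoxymethoxy)methyl}‑2,3‑dihydrofuran | COCO[C@H](c1cc(OC)c(OCc2ccccc2)c(OC)c1)[C@H]1COC(c2cc(OC)c(OCc3ccccc3)c(OC)c2)=C1 | intermediate
19 | methylene oxocarbenium triflate from 18 (not isolated) | C=[O+][C@H](c1cc(OC)c(OCc2ccccc2)c(OC)c1)[C@H]1COC(c2cc(OC)c(OCc3ccccc3)c(OC)c2)=C1.[O-]S(=O)(=O)C(F)(F)F | intermediate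
20 | cis‑fused bicyclic aryl oxocarbenium triflate (not isolated) | COc1cc(C2=[O+]C[C@@H]3[C@@H](c4cc(OC)c(OCc5ccccc5)c(OC)c4)OC[C@H]23)cc(OC)c1OCc1ccccc1.[O-]S(=O)(=O)C(F)(F)F | intermediate
21 | ciwujiatone dibenzyl ether, {(3R,4R,5S)‑5‑[4‑(benzyloxy)‑3,5‑dimethoxyphenyl]‑4‑(hydroxymethyl)oxolan‑3‑yl}[4‑(benzyloxy)‑3,5‑dimethoxyphenyl]methanone | COc1cc(C(=O)[C@H]2CO[C@H](c3cc(OC)c(OCc4ccccc4)c(OC)c3)[C@H]2CO)cc(OC)c1OCc1ccccc1 | intermediate
22 | ciwujiatone, [(3R,4R,5S)‑5‑(4‑hydroxy‑3,5‑dimethoxyphenyl)‑4‑(hydroxymethyl)oxolan‑3‑yl](4‑hydroxy‑3,5‑dimethoxyphenyl)methanone; (2S,3R,4R) in the numbering used above | COc1cc(C(=O)[C@H]2CO[C@H](c3cc(OC)c(O)c(OC)c3)[C@H]2CO)cc(OC)c1O | target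

**Count and risks**

Total step count: 11. Longest linear sequence: 9 steps (steps 3–11 from 5 and 6; equally step 1 and steps 4–11 from 1).

Steps most likely to fail:

Step 10. What may go wrong is ionisation at the benzylic C2–O bond in place of the acetal C–O bond, followed by loss of the C3 proton and aromatisation of ring B to a furan, or cationic oligomerisation of the enol ether before ring A closes. The fallback uses known reactions, sets out from lactone 14 and returns at 21. Claisen-type formylation of 14 (NaH, HCO2Et, THF) would give the α‑hydroxymethylene lactone F1. Cleavage of the MOM ether (TMSOTf, 2,2'‑bipyridyl, CH2Cl2, 0 °C, then water) frees the C2 hydroxyl, which adds to the formyl tautomer and should give the cis‑fused bicyclic lactol F2. Ionic reduction of the lactol (Et3SiH, BF3·OEt2, CH2Cl2, −78 °C) would give the furofuranone F3, in which C4 is again held cis by ring fusion. Addition of aryllithium 15 (THF, −78 °C) and the pH 5 work-up would open the resulting hemiketal to 21. In this variant C5 comes from ethyl formate and the aryl–carbonyl bond is made last.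

Step 9. What may go wrong is acid-induced ionisation of the benzylic methoxymethoxy group or protonation of the enol ether as it forms, leading to aromatisation or dimerisation. The fallback sets out from 14, returns at 18 and joins the aryl group to a preformed enol ether without acid. O‑Phosphorylation of the lactone enolate (KN(SiMe3)2, (PhO)2P(O)Cl, THF–DMPU, −78 °C) would give the ketene acetal phosphate F4. Suzuki–Miyaura coupling of F4 with the arylboronic acid F5 (from aryllithium 15 and B(Oi‑Pr)3, then aqueous NH4Cl) under Pd(PPh3)4, a zerovalent palladium complex, with aqueous Na2CO3 in DMF should give 18 directly; this also bypasses step 8.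

Step 8. What may go wrong is proton transfer from the lactone α‑CH2 to the aryllithium, or collapse of the lactolate before the quench followed by a second addition. The fallback sets out from 14 and returns at 17. Aminolysis of the lactone with MeNH(OMe)·HCl and i‑PrMgCl (THF, −20 °C) would give the hydroxy Weinreb amide F6. After deprotonation of its hydroxyl with one equivalent of i‑PrMgCl, aryllithium 15 should add once to give a chelated tetrahedral intermediate that releases 17 only on work-up.

**Further compounds**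

F1 | step 10 | (4R)‑4‑{(S)‑[4‑(benzyloxy)‑3,5‑dimethoxyphenyl](methoxymethoxy)methyl}‑3‑(hydroxymethylene)dihydrofuran‑2(3H)‑one | COCO[C@H](c1cc(OC)c(OCc2ccccc2)c(OC)c1)[C@H]1COC(=O)C1=CO
F2 | step 10 | (1R,5R,6S)‑6‑[4‑(benzyloxy)‑3,5‑dimethoxyphenyl]‑8‑hydroxy‑3,7‑dioxabicyclo[3.3.0]octan‑2‑one (either configuration at C8) | O=C1OC[C@@H]2[C@@H](c3cc(OC)c(OCc4ccccc4)c(OC)c3)OC(O)[C@H]12
F3 | step 10 | (1R,5R,6S)‑6‑[4‑(benzyloxy)‑3,5‑dimethoxyphenyl]‑3,7‑dioxabicyclo[3.3.0]octan‑2‑one | O=C1OC[C@@H]2[C@@H](c3cc(OC)c(OCc4ccccc4)c(OC)c3)OC[C@H]12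
F4 | step 9 | (R)‑4‑{(S)‑[4‑(benzyloxy)‑3,5‑dimethoxyphenyl](methoxymethoxy)methyl}‑4,5‑dihydrofuran‑2‑yl diphenyl phosphate | COCO[C@H](c1cc(OC)c(OCc2ccccc2)c(OC)c1)[C@H]1COC(OP(=O)(Oc2ccccc2)Oc2ccccc2)=C1
F5 | step 9 | [4‑(benzyloxy)‑3,5‑dimethoxyphenyl]boronic acid | COc1cc(B(O)O)cc(OC)c1OCc1ccccc1
F6 | step 8 | (3R,4S)‑4‑[4‑(benzyloxy)‑3,5‑dimethoxyphenyl]‑3‑(hydroxymethyl)‑N‑methoxy‑4‑(methoxymethoxy)‑N‑methylbutanamide | COCO[C@H](c1cc(OC)c(OCc2ccccc2)c(OC)c1)[C@H](CC(=O)N(C)OC)CO
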